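**Plan**

- Ring atoms carry carotenoid numbers: C1 = CMe2, C2 = CH2, C3 = C–O, C4=C5(CH3), C6 = CH bearing the chain, C7 = first chain carbon.
- Retrosynthesis: the C2-symmetric C40 diol is cut at C7=C8 and C7'=C8' (twofold Julia–Kocienski olefination) into C20 crocetin dialdehyde and two identical C10 ring sulfones.
- Each ring is then cut at C2–C3 and C4=C5. The C3–C4 unit comes from a phosphonoacetyl thioester, the C5–C6–C1–C2 unit from a δ-keto acid made from 3,3-dimethylglutaric anhydride.
- Enabling feature: at the ketone level each ε-ring is a 3-methylcyclohex-2-enone whose C2 methylene sits on the quaternary C1 (a C2 radical has no β-hydrogen and cannot eliminate or rearrange) and whose C5 is a former methyl ketone. A –C(=O)–CH2–P unit can therefore be stitched between a C2 radical and the C5 carbonyl.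
- Forward: anhydride → Evans alkylation → keto acid → one-flask annulation (the only ring-forming event) → ring sulfone → union with the C20 dialdehyde.
- Stereochemistry: C6 from the (R)-oxazolidinone-controlled alkylation; C3 from substrate-controlled hydride delivery cis to the C6 substituent; chain E-geometry from the dialdehyde, the olefination and iodine equilibration.

Key step: step 8

Assumption: crocetin dialdehyde (26) is treated as a purchasable C20 building block.

**Step 1**
Reactants: 1 3,3-dimethylglutaric anhydride; 2 (R)-4-benzyl-1,3-oxazolidin-2-one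
Product: 3 5-[(4R)-4-benzyl-2-oxo-1,3-oxazolidin-3-yl]-3,3-dimethyl-5-oxopentanoic acid
Conditions: 2, n-BuLi, THF, −78 °C; then 1, −78 to 0 °C; aq. HCl work-up
Reagents that add atoms: (R)-4-benzyl-1,3-oxazolidin-2-one (2), O=C1OC[C@@H](Cc2ccccc2)N1
Why: N-acylation of the lithiated oxazolidinone by the symmetrical cyclic anhydride opens the ring once and leaves the second carboxyl free, so no regiochemical question arises.

**Step 2**
Reactants: 3; 4 benzyl bromide
Product: 5 benzyl 5-[(4R)-4-benzyl-2-oxo-1,3-oxazolidin-3-yl]-3,3-dimethyl-5-oxopentanoate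
Conditions: K2CO3, DMF, rt
Reagents that add atoms: benzyl bromide (4), BrCc1ccccc1
Why: carboxylate O-alkylation (SN2) masks the acid as a benzyl ester that should survive enolisation, thiolate and cuprate chemistry and can be removed later under neutral conditions.

**Step 3**
Reactants: 5; 6 benzyl chloromethyl ether
Product: 7 benzyl (4S)-5-[(4R)-4-benzyl-2-oxo-1,3-oxazolidin-3-yl]-4-[(benzyloxy)methyl]-3,3-dimethyl-5-oxopentanoate
Conditions: TiCl4, i-Pr2NEt, CH2Cl2, 0 °C; then 6, 0 °C
Reagents that add atoms: benzyl chloromethyl ether (6), ClCOCc1ccccc1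
Why: Evans alkylation, in which the chelated Z-titanium enolate is attacked by the oxocarbenium-like electrophile on the face opposite the auxiliary benzyl group, so the (R)-auxiliary should give the (4S) centre that becomes C6 (6R) of the ring.

**Step 4**
Reactants: 7; 8 ethanethiol
Product: 9 benzyl (4S)-4-[(benzyloxy)methyl]-5-(ethylsulfanyl)-3,3-dimethyl-5-oxopentanoate
Conditions: EtSH, n-BuLi, THF, 0 °C
Reagents that add atoms: ethanethiol (8), CCS
Why: thiolate-mediated exocyclic cleavage of the hindered N-acyloxazolidinone (transthioesterification) should release the auxiliary and give the thioester without touching the α-stereocentre or the benzyl ester.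

**Step 5**
Reactants: 9; 10 methyllithium
Product: 11 benzyl (4S)-4-[(benzyloxy)methyl]-3,3-dimethyl-5-oxohexanoate
Conditions: Me2CuLi (from MeLi and CuI), Et2O, −78 °C
Reagents that add atoms: lithium dimethylcuprate, [Li+].C[Cu-]C, made in the flask from methyllithium (10), [Li]C
Why: thioester-to-ketone conversion with a Gilman cuprate should stop at the methyl ketone, which is inert to the cuprate at low temperature, and leave the ester and the α-centre untouched.

**Step 6**
Reactants: 11
Product: 12 (4S)-4-[(benzyloxy)methyl]-3,3-dimethyl-5-oxohexanoic acid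
Conditions: H2 (1 atm), Pd/C, pyridine (0.5 equiv), EtOAc, rt
Reagents that add atoms: none
Why: chemoselective catalytic hydrogenolysis should cleave the benzyl ester while pyridine poisoning suppresses cleavage of the benzyl ether, and the neutral conditions keep the β-alkoxy ketone and its α-centre intact.

**Step 7**
Reactants: 13 2-(diethoxyphosphoryl)acetic acid; 14 pyridine-2-thiol
Product: 15 S-(pyridin-2-yl) 2-(diethoxyphosphoryl)ethanethioate
Conditions: DCC, DMAP (cat.), CH2Cl2, 0 °C to rt
Reagents that add atoms: pyridine-2-thiol (14), Sc1ccccn1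
Why: Steglich-type carbodiimide coupling gives the 2-pyridyl thioester that serves as the two-carbon acyl donor in the nickel step.

**Step 8**
Reactants: 12; 15; 16 N-hydroxyphthalimide
Product: 19 (4R)-4-[(benzyloxy)methyl]-3,5,5-trimethylcyclohex-2-en-1-one, via redox-active ester 17 (not isolated), via keto phosphonate 18 (not isolated)
Conditions: 16, DIC, DMAP (cat.), THF, rt; then 15, NiBr2(dme) (10 mol %), 4,4'-di-tert-butyl-2,2'-bipyridine, Zn, DMA, rt; then LiCl, DBU, MeCN, 50 °C
Reagents that add atoms: S-(pyridin-2-yl) 2-(diethoxyphosphoryl)ethanethioate (15), CCOP(=O)(OCC)CC(=O)Sc1ccccn1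
Why: Carbodiimide activation gives ester 17; zerovalent nickel inserts into the acyl–sulfur bond of 15, single-electron reduction of 17 releases CO2 and the primary C2 radical (next to the quaternary C1, so no β-hydrogen and no 1,2-shift), and radical capture at nickel with reductive elimination forms the C2–C3 bond of 18; DBU/LiCl then deprotonates C4, the phosphonate carbanion adds to the C5 methyl ketone and the oxaphosphetane collapses to the C4=C5 double bond. The closest known reaction types are the nickel-catalysed decarboxylative cross-electrophile ketone synthesis from redox-active esters and 2-pyridyl thioesters, and the intramolecular Horner–Wadsworth–Emmons cyclohexenone synthesis under Masamune–Roush conditions. The six-membered ring closes in a 6-(enolendo)-exo-trig mode, with the phosphonate-stabilised C4 attacking the C5 carbonyl whose oxygen lies outside the ring. No new stereocentre is created, and the C6 centre from step 3 should be carried through because the amine base deprotonates only the β-ketophosphonate CH2 and not the hindered ketone α-CH. The selectivity needed is regiochemical: only C4 carries phosphorus, so the alkene can form only between C4 and C5, which excludes the alternative aldol mode (C5-methyl enolate onto the C3 ketone) and an alkene conjugated through C6. Chemoselectivity of the radical stage rests on the acyl-nickel partner intercepting the radical faster than hydrogen transfer from the benzylic ether.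

**Step 9**
Reactants: 19
Product: 20 (4R)-4-(hydroxymethyl)-3,5,5-trimethylcyclohex-2-en-1-one
Conditions: BCl3, CH2Cl2, −78 °C; MeOH quench
Reagents that add atoms: none
Why: Lewis-acid debenzylation, in which BCl3 coordinates the ether oxygen and chloride removes the benzyl group at low temperature, should leave the enone and the γ-stereocentre untouched.

**Step 10**
Reactants: 20; 21 1-phenyl-1H-tetrazole-5-thiol
Product: 22 (4R)-3,5,5-trimethyl-4-{[(1-phenyl-1H-tetrazol-5-yl)sulfanyl]methyl}cyclohex-2-en-1-one
Conditions: PPh3, DIAD, THF, 0 °C to rt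
Reagents that add atoms: 1-phenyl-1H-tetrazole-5-thiol (21), Sc1nnnn1-c1ccccc1
Why: Mitsunobu thioetherification, in which the acidic thiol displaces the activated primary hydroxyl (SN2 at CH2, no stereocentre involved), runs under neutral conditions that avoid vinylogous β-elimination from the enone.

**Step 11**
Reactants: 22
Product: 23 (1R,4R)-3,5,5-trimethyl-4-{[(1-phenyl-1H-tetrazol-5-yl)sulfanyl]methyl}cyclohex-2-en-1-ol
Conditions: LiBH(s-Bu)3 (L-Selectride), THF, −78 °C; aq. NH4Cl
Reagents that add atoms: none
Why: 1,2-reduction of the β,β-disubstituted enone by the bulky hydride should occur equatorially, anti to the axial C1 methyl group that shields the other face, in the half-chair with the C6 substituent pseudoaxial, which places the new hydroxyl trans to the C6 side chain (3R).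

**Step 12**
Reactants: 23; 24 hydrogen peroxide
Product: 25 (1R,4R)-3,5,5-trimethyl-4-{[(1-phenyl-1H-tetrazol-5-yl)sulfonyl]methyl}cyclohex-2-en-1-ol
Conditions: (NH4)6Mo7O24·4H2O (cat.), 30% H2O2, EtOH, 0 °C to rt
Reagents that add atoms: hydrogen peroxide (24), OO
Why: molybdate-catalysed peroxide oxidation of the sulfide to the sulfone should be chemoselective over the trisubstituted alkene and the secondary alcohol.

**Step 13**
Reactants: 25 (2.2 equiv); 26 crocetin dialdehyde, (2E,4E,6E,8E,10E,12E,14E)-2,6,11,15-tetramethylhexadeca-2,4,6,8,10,12,14-heptaenedial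
Product: 27 (3R,3'R,6R,6'R)-ε,ε-carotene-3,3'-diol (all-E), the target
Conditions: KN(SiMe3)2 (4.6 equiv), THF, −78 °C to rt; then I2 (cat.), toluene, daylight, rt
Reagents that add atoms: crocetin dialdehyde (26), O=C/C(C)=C/C=C/C(C)=C/C=C/C=C(C)/C=C/C=C(C)/C=O
Why: twofold Julia–Kocienski olefination, in which each sulfonyl carbanion adds to an aldehyde terminus and Smiles rearrangement with loss of SO2 and the tetrazolone forms C7=C8 and C7'=C8' directly, followed by iodine-catalysed equilibration to the thermodynamically preferred all-E polyene; C6 is not acidified by the sulfone and should not epimerise.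

**Compound list**

1 | 3,3-dimethylglutaric anhydride | CC1(C)CC(=O)OC(=O)C1 | starting material
2 | (R)-4-benzyl-1,3-oxazolidin-2-one | O=C1OC[C@@H](Cc2ccccc2)N1 | starting material
3 | 5-[(4R)-4-benzyl-2-oxo-1,3-oxazolidin-3-yl]-3,3-dimethyl-5-oxopentanoic acid | O=C1OC[C@@H](Cc2ccccc2)N1C(=O)CC(C)(C)CC(=O)O | intermediate
4 | benzyl bromide | BrCc1ccccc1 | starting material
5 | benzyl 5-[(4R)-4-benzyl-2-oxo-1,3-oxazolidin-3-yl]-3,3-dimethyl-5-oxopentanoate | O=C1OC[C@@H](Cc2ccccc2)N1C(=O)CC(C)(C)CC(=O)OCc1ccccc1 | intermediate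
6 | benzyl chloromethyl ether | ClCOCc1ccccc1 | starting material
7 | benzyl (4S)-5-[(4R)-4-benzyl-2-oxo-1,3-oxazolidin-3-yl]-4-[(benzyloxy)methyl]-3,3-dimethyl-5-oxopentanoate | O=C1OC[C@@H](Cc2ccccc2)N1C(=O)[C@H](COCc1ccccc1)C(C)(C)CC(=O)OCc1ccccc1 | intermediate
8 | ethanethiol | CCS | starting material
9 | benzyl (4S)-4-[(benzyloxy)methyl]-5-(ethylsulfanyl)-3,3-dimethyl-5-oxopentanoate | CCSC(=O)[C@H](COCc1ccccc1)C(C)(C)CC(=O)OCc1ccccc1 | intermediate
10 | methyllithium | [Li]C | starting material
11 | benzyl (4S)-4-[(benzyloxy)methyl]-3,3-dimethyl-5-oxohexanoate | CC(=O)[C@H](COCc1ccccc1)C(C)(C)CC(=O)OCc1ccccc1 | intermediate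
12 | (4S)-4-[(benzyloxy)methyl]-3,3-dimethyl-5-oxohexanoic acid | CC(=O)[C@H](COCc1ccccc1)C(C)(C)CC(=O)O | intermediate
13 | 2-(diethoxyphosphoryl)acetic acid | OC(=O)CP(=O)(OCC)OCC | starting material
14 | pyridine-2-thiol | Sc1ccccn1 | starting material
15 | S-(pyridin-2-yl) 2-(diethoxyphosphoryl)ethanethioate | CCOP(=O)(OCC)CC(=O)Sc1ccccn1 | intermediate
16 | N-hydroxyphthalimide | ON1C(=O)c2ccccc2C1=O | starting material
17 | 1,3-dioxoisoindolin-2-yl (4S)-4-[(benzyloxy)methyl]-3,3-dimethyl-5-oxohexanoate | CC(=O)[C@H](COCc1ccccc1)C(C)(C)CC(=O)ON1C(=O)c2ccccc2C1=O | intermediate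
18 | diethyl {(5S)-5-[(benzyloxy)methyl]-4,4-dimethyl-2,6-dioxoheptyl}phosphonate | CC(=O)[C@H](COCc1ccccc1)C(C)(C)CC(=O)CP(=O)(OCC)OCC | intermediate
19 | (4R)-4-[(benzyloxy)methyl]-3,5,5-trimethylcyclohex-2-en-1-one | CC1=CC(=O)CC(C)(C)[C@H]1COCc1ccccc1 | intermediate
20 | (4R)-4-(hydroxymethyl)-3,5,5-trimethylcyclohex-2-en-1-one | CC1=CC(=O)CC(C)(C)[C@H]1CO | intermediate
21 | 1-phenyl-1H-tetrazole-5-thiol | Sc1nnnn1-c1ccccc1 | starting material
22 | (4R)-3,5,5-trimethyl-4-{[(1-phenyl-1H-tetrazol-5-yl)sulfanyl]methyl}cyclohex-2-en-1-one | CC1=CC(=O)CC(C)(C)[C@H]1CSc1nnnn1-c1ccccc1 | intermediate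
23 | (1R,4R)-3,5,5-trimethyl-4-{[(1-phenyl-1H-tetrazol-5-yl)sulfanyl]methyl}cyclohex-2-en-1-ol | CC1=C[C@H](O)CC(C)(C)[C@H]1CSc1nnnn1-c1ccccc1 | intermediate
24 | hydrogen peroxide | OO | starting material
25 | (1R,4R)-3,5,5-trimethyl-4-{[(1-phenyl-1H-tetrazol-5-yl)sulfonyl]methyl}cyclohex-2-en-1-ol | CC1=C[C@H](O)CC(C)(C)[C@H]1CS(=O)(=O)c1nnnn1-c1ccccc1 | intermediate
26 | crocetin dialdehyde (all-E) | O=C/C(C)=C/C=C/C(C)=C/C=C/C=C(C)/C=C/C=C(C)/C=O | starting material
27 | (3R,3'R,6R,6'R)-ε,ε-carotene-3,3'-diol | CC1=C[C@H](O)CC(C)(C)[C@H]1/C=C/C(C)=C/C=C/C(C)=C/C=C/C=C(C)/C=C/C=C(C)/C=C/[C@H]1C(C)=C[C@H](O)CC1(C)C | target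

**Step count and risks**

Total steps: 13. Longest linear sequence: 12 (steps 1–6 and 8–13); step 7 is a side branch.

Most likely to fail:

1. Step 8. The primary radical may be reduced or abstract hydrogen before it is captured at nickel, and closure onto the hindered methyl ketone may be slow enough for base-induced epimerisation at C6. Fallback (from 12, back to the route at 19): a polar, stepwise sequence. Iododecarboxylation of 12 with PhI(OAc)2 and I2 under visible light would give (3S)-3-[(benzyloxy)methyl]-5-iodo-4,4-dimethylpentan-2-one F1. Zinc insertion (Zn, LiCl, THF) would give {(3S)-3-[(benzyloxy)methyl]-2,2-dimethyl-4-oxopentyl}zinc iodide F2, which tolerates the ketone. Fukuyama coupling of F2 with thioester 15 (PdCl2(PPh3)2 cat.) would give 18 as an isolated compound, and NaH in THF would then close it to 19.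

2. Step 11. Facial selectivity of hydride delivery may be insufficient, giving the cis alcohol, or conjugate reduction may compete. Fallback (from 22, back at 23): set C3 by inversion instead of facial selectivity. Luche reduction (NaBH4, CeCl3, MeOH) would give the alcohol mixture, from which (1S,4R)-3,5,5-trimethyl-4-{[(1-phenyl-1H-tetrazol-5-yl)sulfanyl]methyl}cyclohex-2-en-1-ol F3 is separated. Mitsunobu inversion with 4-nitrobenzoic acid (PPh3, DIAD) would give (1R,4R)-3,5,5-trimethyl-4-{[(1-phenyl-1H-tetrazol-5-yl)sulfanyl]methyl}cyclohex-2-en-1-yl 4-nitrobenzoate F4, and methanolysis (K2CO3, MeOH) would give 23.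

3. Step 13. The second olefination may stall, the hydroxy sulfone dianion may self-condense, or E-selectivity may be low with the conjugated dialdehyde. Fallback (from 20, back at 27): a Wittig union at the same bonds. Reduction of 20 with LiBH(s-Bu)3 would give (1R,4R)-4-(hydroxymethyl)-3,5,5-trimethylcyclohex-2-en-1-ol F5. Selective iodination of the primary hydroxyl (I2, PPh3, imidazole) would give (1R,4R)-4-(iodomethyl)-3,5,5-trimethylcyclohex-2-en-1-ol F6. Heating with PPh3 in MeCN would give {[(1R,4R)-4-hydroxy-2,6,6-trimethylcyclohex-2-en-1-yl]methyl}triphenylphosphonium iodide F7. Twofold Wittig reaction of F7 with 26 (NaN(SiMe3)2, THF), then iodine-catalysed isomerisation of the Z-rich product, would give 27.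

**Further compounds**

F1 | step 8 | (3S)-3-[(benzyloxy)methyl]-5-iodo-4,4-dimethylpentan-2-one | CC(=O)[C@H](COCc1ccccc1)C(C)(C)CI
F2 | step 8 | {(3S)-3-[(benzyloxy)methyl]-2,2-dimethyl-4-oxopentyl}zinc iodide | CC(=O)[C@H](COCc1ccccc1)C(C)(C)C[Zn]I
F3 | step 11 | (1S,4R)-3,5,5-trimethyl-4-{[(1-phenyl-1H-tetrazol-5-yl)sulfanyl]methyl}cyclohex-2-en-1-ol | CC1=C[C@@H](O)CC(C)(C)[C@H]1CSc1nnnn1-c1ccccc1
F4 | step 11 | (1R,4R)-3,5,5-trimethyl-4-{[(1-phenyl-1H-tetrazol-5-yl)sulfanyl]methyl}cyclohex-2-en-1-yl 4-nitrobenzoate | CC1=C[C@H](OC(=O)c2ccc(cc2)[N+](=O)[O-])CC(C)(C)[C@H]1CSc1nnnn1-c1ccccc1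
F5 | step 13 | (1R,4R)-4-(hydroxymethyl)-3,5,5-trimethylcyclohex-2-en-1-ol | CC1=C[C@H](O)CC(C)(C)[C@H]1CO
F6 | step 13 | (1R,4R)-4-(iodomethyl)-3,5,5-trimethylcyclohex-2-en-1-ol | CC1=C[C@H](O)CC(C)(C)[C@H]1CI
F7 | step 13 | {[(1R,4R)-4-hydroxy-2,6,6-trimethylcyclohex-2-en-1-yl]methyl}triphenylphosphonium iodide | CC1=C[C@H](O)CC(C)(C)[C@H]1C[P+](c1ccccc1)(c1ccccc1)c1ccccc1.[I-]
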